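Ring A of this eudesmane (C1–C4, C5, C10; eudesmane numbering) is assembled as a cyclobutane and enlarged by two atoms. Its only functionalised carbon, C4, sits next to ring-fusion C5, whose neighbour C10 is quaternary, so C4 can serve as the carbinol of a cyclobutanol carried on the C5=C10 olefin of a ring B unit from (S)-piperitone. Photocatalytic alkoxy-radical β-scission then opens the four-membered ring and the tethered radical re-closes on C10 (6-endo), giving the trans-decalone with C10 and C5 set in one operation. Methyl addition to C4, then a malonate/Knoevenagel–Doebner sequence at O6 with isovanillin, completes the isoferulate.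

Key step: step 4

Remark: eudesmane atom numbering is used throughout (ring A = C1–C5, C10; ring B = C5–C10; C6 carries the ester oxygen, C7 the isopropyl group), and (S)-(+)-piperitone of high enantiomeric purity is taken as commercially available.

Step 1
Reactants: 1 (S)-(+)-piperitone [(6S)-3-methyl-6-(propan-2-yl)cyclohex-2-en-1-one]
Product: 3 (6S)-2-bromo-3-methyl-6-(propan-2-yl)cyclohex-2-en-1-one, via dibromide 2 (not isolated)
Conditions: Br2, CH2Cl2, 0 °C; then Et3N, 0 °C to rt
Reagents that add atoms: bromine, BrBr
Why: Electrophilic addition of bromine to the enone C5=C10 bond followed by amine-induced dehydrobromination (bromination–dehydrobromination of an enone) should place bromine on C5, and the short, cold exposure to Et3N should leave the C7 stereocentre intact.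

Step 2
Reactants: 3 (6S)-2-bromo-3-methyl-6-(propan-2-yl)cyclohex-2-en-1-one
Product: 4 (1R,6S)-2-bromo-3-methyl-6-(propan-2-yl)cyclohex-2-en-1-ol
Conditions: LiBH(s-Bu)3, THF, −78 °C; then H2O
Reagents that add atoms: none
Why: 1,2-Reduction of the β,β-disubstituted bromoenone by the bulky borohydride (hindered-hydride carbonyl reduction) should deliver hydride to C6 from the face opposite the adjacent isopropyl group (equatorial attack, as in menthone to neomenthol), setting the 6β-hydroxyl cis to isopropyl.

Step 3
Reactants: 4 (1R,6S)-2-bromo-3-methyl-6-(propan-2-yl)cyclohex-2-en-1-ol; 5 cyclobutanone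
Product: 7 1-[(5S,6R)-6-hydroxy-2-methyl-5-(propan-2-yl)cyclohex-1-en-1-yl]cyclobutan-1-ol, via dilithio alkoxide 6 (not isolated)
Conditions: t-BuLi (3.1 equiv), THF, −78 °C; then 5, −78 to −20 °C; then H2O
Reagents that add atoms: none
Why: Hydroxyl deprotonation and bromine–lithium exchange (the third equivalent destroys the t-BuBr formed) should give a vinyllithium that adds 1,2 to the strained ketone (organolithium carbonyl addition); the new carbinol C4 carries two identical ring arms and is not a stereocentre.

Step 4
Reactants: 7 1-[(5S,6R)-6-hydroxy-2-methyl-5-(propan-2-yl)cyclohex-1-en-1-yl]cyclobutan-1-ol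
Product: 8 (4aR,7S,8R,8aS)-8-hydroxy-4a-methyl-7-(propan-2-yl)octahydronaphthalen-1(2H)-one (trans-fused 6β-hydroxy-15-nor-5αH-eudesman-4-one)
Conditions: [Ir(dF(CF3)ppy)2(5,5'-d(CF3)bpy)]PF6 (2 mol %), 2,4,6-collidine, CH2Cl2 (0.02 M), blue LEDs, rt
Reagents that add atoms: none
Why: Excited trivalent iridium and collidine take an electron and a proton from a hydroxyl of 7 (proton-coupled electron transfer); the O4 alkoxy radical, formed directly or from the O6 radical by hydrogen-atom relay across the internal O–H···O bond, undergoes strain-driven β-scission of a C4–CH2 bond of the cyclobutane, the primary radical adds to C10 of the unveiled C4(=O)–C5=C10 enone, and divalent iridium reduces the C5 α-keto radical before protonation. The closest known reaction type is the photocatalytic two-atom (n+2) ring expansion of 1-alkenyl cycloalkanols by alkoxy-radical scission and endo recombination. Ring A closes by 6-endo-trig radical addition, so that the four-membered ring C1–C4 takes up C5 and C10 and becomes six-membered. C10 is controlled by C6 and C7: the C6 hydroxyl hydrogen-bonds to the C4 carbonyl in the enone plane, the cis isopropyl group is then pseudoaxial, and axial attack should reach C10 from the opposite α-face, leaving the methyl group β. C5 should be protonated anti to the now axial C10 methyl and the 6β-oxygen, giving the 5α-H trans-decalin, which is also the epimer favoured at equilibrium through the enol. The step needs endo attack at C10 over exo attack at C5 and cyclobutane scission over chemistry at the secondary O6–H, secured by polarity matching plus the tertiary α-keto radical formed and by the ring strain of the cyclobutanol.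

Step 5
Reactants: 8 (4aR,7S,8R,8aS)-8-hydroxy-4a-methyl-7-(propan-2-yl)octahydronaphthalen-1(2H)-one
Product: 9 (1S,4aR,7S,8R,8aS)-1,4a-dimethyl-7-(propan-2-yl)decahydronaphthalene-1,8-diol (eudesmane-4β,6β-diol)
Conditions: MeLi (4 equiv), Et2O, −78 to 0 °C; then H2O
Reagents that add atoms: methyllithium, [Li]C
Why: Methyllithium should first form the O6 alkoxide and then add to the C4 ketone (1,2-addition of an organolithium) from the α-face, because the β-face is closed by the axial C10 methyl and the lithium-bound 6β-oxygen, so the new methyl is equatorial (α) and the 4-hydroxyl axial (β).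

Step 6
Reactants: 9 eudesmane-4β,6β-diol; 10 Meldrum's acid (2,2-dimethyl-1,3-dioxane-4,6-dione)
Product: 11 3-oxo-3-[(4β-hydroxyeudesman-6β-yl)oxy]propanoic acid (O6 hydrogen malonate of 9)
Conditions: toluene, 100 °C
Reagents that add atoms: none
Why: Thermal alcoholysis of Meldrum's acid (acyl transfer with loss of acetone) should acylate only the secondary 6β-hydroxyl, the tertiary 4-hydroxyl being too hindered to react.

Step 7
Reactants: 11 O6 hydrogen malonate of 9; 12 isovanillin (3-hydroxy-4-methoxybenzaldehyde)
Product: 14 4β-hydroxyeudesman-6β-yl (E)-3-(3-hydroxy-4-methoxyphenyl)prop-2-enoate (target), via arylidene malonate 13 (not isolated)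
Conditions: pyridine, piperidine (cat.), 80 °C
Reagents that add atoms: none
Why: Knoevenagel condensation of the malonate methylene with the aldehyde followed by pyridine-promoted decarboxylation (Doebner modification) should give the (E)-cinnamate directly and tolerates the free phenol and the tertiary alcohol.

Compound list

1 | (S)-(+)-piperitone, (6S)-3-methyl-6-(propan-2-yl)cyclohex-2-en-1-one | CC(C)[C@@H]1CCC(C)=CC1=O | starting material
2 | (6S)-2,3-dibromo-3-methyl-6-(propan-2-yl)cyclohexan-1-one (trans-dibromide, configuration at the two bromine-bearing carbons not controlled) | CC(C)[C@@H]1CCC(C)(Br)C(Br)C1=O | intermediate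
3 | (6S)-2-bromo-3-methyl-6-(propan-2-yl)cyclohex-2-en-1-one | CC(C)[C@@H]1CCC(C)=C(Br)C1=O | intermediate
4 | (1R,6S)-2-bromo-3-methyl-6-(propan-2-yl)cyclohex-2-en-1-ol (hydroxyl cis to isopropyl) | O[C@H]1C(Br)=C(C)CC[C@H]1C(C)C | intermediate
5 | cyclobutanone | O=C1CCC1 | starting material
6 | lithium (1R,6S)-2-lithio-3-methyl-6-(propan-2-yl)cyclohex-2-en-1-olate (dilithio alkoxide) | [Li]O[C@H]1C([Li])=C(C)CC[C@H]1C(C)C | intermediate
7 | 1-[(5S,6R)-6-hydroxy-2-methyl-5-(propan-2-yl)cyclohex-1-en-1-yl]cyclobutan-1-ol | O[C@H]1C(C2(O)CCC2)=C(C)CC[C@H]1C(C)C | intermediate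
8 | (4aR,7S,8R,8aS)-8-hydroxy-4a-methyl-7-(propan-2-yl)octahydronaphthalen-1(2H)-one (trans-fused; 6β-OH, 5α-H, 7β-isopropyl, 10β-methyl) | O[C@H]1[C@@H]2[C@](C)(CCCC2=O)CC[C@H]1C(C)C | intermediate
9 | (1S,4aR,7S,8R,8aS)-1,4a-dimethyl-7-(propan-2-yl)decahydronaphthalene-1,8-diol (eudesmane-4β,6β-diol; 5α-H, 7β-isopropyl, 10β-methyl) | O[C@H]1[C@@H]2[C@](C)(CCC[C@]2(C)O)CC[C@H]1C(C)C | intermediate
10 | Meldrum's acid, 2,2-dimethyl-1,3-dioxane-4,6-dione | CC1(C)OC(=O)CC(=O)O1 | starting material
11 | 3-oxo-3-[(4β-hydroxyeudesman-6β-yl)oxy]propanoic acid (hydrogen malonate at O6 of 9) | OC(=O)CC(=O)O[C@H]1[C@@H]2[C@](C)(CCC[C@]2(C)O)CC[C@H]1C(C)C | intermediate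
12 | isovanillin, 3-hydroxy-4-methoxybenzaldehyde | COc1ccc(C=O)cc1O | starting material
13 | 2-[(4β-hydroxyeudesman-6β-yl)oxycarbonyl]-3-(3-hydroxy-4-methoxyphenyl)prop-2-enoic acid (arylidene malonate, olefin geometry not defined) | COc1ccc(C=C(C(O)=O)C(=O)O[C@H]2[C@@H]3[C@](C)(CCC[C@]3(C)O)CC[C@H]2C(C)C)cc1O | intermediate
14 | 4β-hydroxyeudesman-6β-yl (E)-3-(3-hydroxy-4-methoxyphenyl)prop-2-enoate (6-O-isoferulate of 9) | COc1ccc(/C=C/C(=O)O[C@H]2[C@@H]3[C@](C)(CCC[C@]3(C)O)CC[C@H]2C(C)C)cc1O | target

Total step count: 7. Longest linear sequence: 7 steps (1 to 14).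

Steps most likely to fail

Step 4. Three processes could undermine it: hydrogen-atom or electron transfer at the free secondary O6–H, quenching of the primary radical before the hindered 6-endo closure on the fully substituted C10, and incomplete face control at C10. The fallback sets out from 7 and returns at 8; it masks O6 and separates ring opening from ring closure. Selective silylation of the secondary hydroxyl (TBSCl, imidazole, DMF) should give 1-[(5S,6R)-6-(tert-butyldimethylsilyloxy)-2-methyl-5-(propan-2-yl)cyclohex-1-en-1-yl]cyclobutan-1-ol F1. Hypoiodite fragmentation of the remaining tertiary cyclobutanol (PhI(OAc)2, I2, visible light, CH2Cl2) should open the four-membered ring to the 4-iodobutanoyl cyclohexene F2. Chain cyclisation at high dilution (Bu3SnH, AIBN, benzene, 80 °C) should close ring A on C10, anti to the pseudoaxial silyloxy group, to give the 6β-silyloxy decalone F3. Bu4NF in THF then returns 8.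

Step 6. Acylation of the axial, doubly flanked 6β-hydroxyl may be too slow, so that acid-promoted dehydration of the tertiary 4-hydroxyl or decarboxylation of the half ester takes over. The fallback sets out from 9 and returns at 14; it uses a small, reactive acylating agent and builds the olefin by phosphonate chemistry. Bromoacetyl bromide and pyridine in CH2Cl2 at 0 °C should give the 4β-hydroxyeudesman-6β-yl bromoacetate F4. A Michaelis–Arbuzov reaction with P(OEt)3 at 110 °C should convert it into the 4β-hydroxyeudesman-6β-yl (diethoxyphosphoryl)acetate F5. Horner–Wadsworth–Emmons olefination with 12 (LiCl, DBU, MeCN, rt) should then give 14 with the (E)-olefin.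

Step 5. Enolisation of the hindered ketone by MeLi, or retro-aldol opening of ring B through the O6 alkoxide, may outrun carbonyl addition. The fallback sets out from 8 and returns at 9. A Corey–Chaykovsky reaction (Me3SI, KOt-Bu, DMSO/THF) should deliver the methylene from the open α-face and give the 4,15-epoxy-eudesman-6β-ol (spiro-epoxide, methylene α, oxygen β) F6. Hydride opening at the methylene (LiAlH4, THF, 0 °C) then returns 9.

Further compounds

F1 | step 4 | 1-[(5S,6R)-6-(tert-butyldimethylsilyloxy)-2-methyl-5-(propan-2-yl)cyclohex-1-en-1-yl]cyclobutan-1-ol | CC(C)(C)[Si](C)(C)O[C@H]1C(C2(O)CCC2)=C(C)CC[C@H]1C(C)C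
F2 | step 4 | 1-[(5S,6R)-6-(tert-butyldimethylsilyloxy)-2-methyl-5-(propan-2-yl)cyclohex-1-en-1-yl]-4-iodobutan-1-one | CC(C)(C)[Si](C)(C)O[C@H]1C(C(=O)CCCI)=C(C)CC[C@H]1C(C)C
F3 | step 4 | (4aR,7S,8R,8aS)-8-(tert-butyldimethylsilyloxy)-4a-methyl-7-(propan-2-yl)octahydronaphthalen-1(2H)-one | CC(C)(C)[Si](C)(C)O[C@H]1[C@@H]2[C@](C)(CCCC2=O)CC[C@H]1C(C)C
F4 | step 6 | 4β-hydroxyeudesman-6β-yl bromoacetate | BrCC(=O)O[C@H]1[C@@H]2[C@](C)(CCC[C@]2(C)O)CC[C@H]1C(C)C
F5 | step 6 | 4β-hydroxyeudesman-6β-yl (diethoxyphosphoryl)acetate | CCOP(=O)(OCC)CC(=O)O[C@H]1[C@@H]2[C@](C)(CCC[C@]2(C)O)CC[C@H]1C(C)C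
F6 | step 5 | 4,15-epoxy-15-... spiro-epoxide of 8: (4β-O,15-methylene α)-4,15-epoxyeudesman-6β-ol | O[C@H]1[C@@H]2[C@](C)(CCC[C@]2(C3)O3)CC[C@H]1C(C)C
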